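**Retrosynthetic overview**

- Ring numbering (1,2-dihydronaphthalene): C1 is the CH bonded to C8a that carries the (R)-side-chain ester; C2 is the CH carrying the catechol ring, cis to the C1 carboxyl; C3 is the alkene carbon with the (S)-side-chain ester; C4 is the alkene CH; OH on C7 and C8. Ring A is the benzo ring, ring B the carbocycle C1–C4/C4a/C8a. The ring centres read as (1S,2S).
- Feature: the C1 carboxyl carbon and C4 stand 1,4 across ring B. A temporary lactone bridge C4–O–C(=O)–C1 therefore turns ring A plus C1 and C4 into a 2-benzopyran-3-one diene and leaves C2–C3 as an (E)-caffeate dienophile.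
- Disconnections, backwards: four catechol acetonides; the C1 ester C–O bond (Mitsunobu, inversion of the (S)-hydroxy ester); C3=C4 and the free C1 acid from the bridged lactone by β-elimination; C1–C2 and C3–C4 by [4+2] cycloaddition.
- Fragments: the formylarylacetic acid from 2-bromo-3-hydroxy-4-methoxybenzaldehyde (malonate arylation); dienophile and hydroxy ester from 5-bromo-2,2-dimethyl-1,3-benzodioxole (Heck reaction; Grignard opening of methyl (S)-glycidate).
- Ring order: ring A and the three catechol rings are bought; the lactone (pyranone) ring is closed first, ring B is closed on it in the cycloaddition, and the lactone ring is then opened again.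

Key step: step 8

Remark: the formylarylacetic acid may sit as its ring-closed lactol (1-hydroxyisochroman-3-one form); both forms dehydrate to the same pyranone, so it is drawn open-chain.

**Route**

Step 1
Reactants: 1 5-bromo-2,2-dimethyl-1,3-benzodioxole; 2 methyl (S)-glycidate
Product: 4 methyl (2S)-3-(2,2-dimethyl-1,3-benzodioxol-5-yl)-2-hydroxypropanoate, via aryl Grignard reagent 3 (not isolated)
Conditions: Mg, THF, reflux; then CuI (10 mol %), 2, THF, −40 to −20 °C; aq NH4Cl
Reagents that add atoms: none
Why: Copper-catalysed Grignard opening of a terminal epoxide: the aryl copper species from 3 and CuI attacks the unsubstituted CH2 of the glycidate in SN2 fashion faster than the Grignard reagent adds to the ester at low temperature, and since the C2–O bond is not touched the (S) centre of 2 passes unchanged into 4.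

Step 2
Reactants: 1 5-bromo-2,2-dimethyl-1,3-benzodioxole; 5 acrylic acid
Product: 6 (2E)-3-(2,2-dimethyl-1,3-benzodioxol-5-yl)prop-2-enoic acid
Conditions: Pd(OAc)2 (2 mol %), P(o-tol)3, Et3N, DMF, 100 °C; cold aq citric acid
Reagents that add atoms: none
Why: Mizoroki–Heck reaction: oxidative addition of the aryl bromide to zerovalent palladium, syn insertion of acrylic acid and syn β-hydride elimination should give the (E)-cinnamic acid, and the ketal is inert to the basic medium.

Step 3
Reactants: 4 methyl (2S)-3-(2,2-dimethyl-1,3-benzodioxol-5-yl)-2-hydroxypropanoate; 6 (2E)-3-(2,2-dimethyl-1,3-benzodioxol-5-yl)prop-2-enoic acid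
Product: 7 methyl (2S)-3-(2,2-dimethyl-1,3-benzodioxol-5-yl)-2-{[(2E)-3-(2,2-dimethyl-1,3-benzodioxol-5-yl)prop-2-enoyl]oxy}propanoate (the dienophile)
Conditions: EDC·HCl, DMAP (cat.), CH2Cl2, 0 °C to rt
Reagents that add atoms: none
Why: Steglich-type carbodiimide esterification: the carbinol C–O bond of 4 is not broken, so (S) is retained, and the cinnamic acid has no α-stereocentre to lose on activation.

Step 4
Reactants: 8 2-bromo-3-hydroxy-4-methoxybenzaldehyde
Product: 9 2-bromo-3,4-dihydroxybenzaldehyde
Conditions: BBr3, CH2Cl2, −78 to 0 °C; H2O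
Reagents that add atoms: none
Why: Lewis-acid cleavage of an aryl methyl ether: boron binds the methoxy oxygen and bromide removes the methyl group by SN2, while the aldehyde and the aryl bromide are returned unchanged by the aqueous work-up.

Step 5
Reactants: 9 2-bromo-3,4-dihydroxybenzaldehyde
Product: 11 4-bromo-5-(dimethoxymethyl)-2,2-dimethyl-1,3-benzodioxole, via acetonide aldehyde 10 (not isolated)
Conditions: 2,2-dimethoxypropane, TsOH·H2O (cat.), benzene, reflux, MeOH removed on 4 Å MS; cool, HC(OMe)3, rt; Et3N, basic work-up
Reagents that add atoms: 2,2-dimethoxypropane COC(C)(C)OC; trimethyl orthoformate COC(OC)OC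
Why: Acid-catalysed transketalisation closes the five-membered catechol ketal as methanol is removed, and acetalisation of the aldehyde with the orthoformate then masks it against Knoevenagel condensation with the malonate anion in step 6.

Step 6
Reactants: 11 4-bromo-5-(dimethoxymethyl)-2,2-dimethyl-1,3-benzodioxole; 12 diethyl malonate
Product: 13 diethyl 2-[5-(dimethoxymethyl)-2,2-dimethyl-1,3-benzodioxol-4-yl]propanedioate
Conditions: Pd(OAc)2 (3 mol %), P(t-Bu)3·HBF4, K3PO4, toluene, 90 °C
Reagents that add atoms: none
Why: Palladium-catalysed α-arylation of a malonate enolate: oxidative addition of the aryl bromide to zerovalent palladium, exchange of bromide for the potassium enolate and reductive elimination driven by the bulky phosphine should form the aryl–C bond, and both ketal and acetal tolerate the mild base.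

Step 7
Reactants: 13 diethyl 2-[5-(dimethoxymethyl)-2,2-dimethyl-1,3-benzodioxol-4-yl]propanedioate
Product: 16 2-(5-formyl-2,2-dimethyl-1,3-benzodioxol-4-yl)acetic acid, via acetal malonic acid 14 (not isolated), via formyl malonic acid 15 (not isolated)
Conditions: KOH, EtOH/H2O, 60 °C; 1 M HCl to pH 2, 0 °C to rt; extract; toluene, 90 °C
Reagents that add atoms: potassium hydroxide [K+].[OH-]; water O
Why: Ester saponification, acid hydrolysis of the benzaldehyde dimethyl acetal and thermal decarboxylation of the arylmalonic acid through its cyclic six-membered transition state; the catechol ketal hydrolyses far more slowly than the acetal and no mineral acid is present during the heating.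

Step 8
Reactants: 16 2-(5-formyl-2,2-dimethyl-1,3-benzodioxol-4-yl)acetic acid; 7 the dienophile
Product: 18 endo bridged lactone adduct (1S,2R,3S,4R in the ring numbering of the overview), via benzopyranone diene 17 (not isolated)
Conditions: Ac2O, toluene, 105 °C, 16 (excess) added slowly to 7; chromatography
Reagents that add atoms: none
Why: Ac2O converts 16 through its mixed anhydride into the o-quinoid pyranone 17 (6-exo-trig O-acylation by the formyl/lactol oxygen, then loss of AcOH), and 17 is trapped by 7 in a concerted, asynchronous, suprafacial [4+2] cycloaddition, the closest known reaction type being the Diels–Alder trapping of 2-benzopyran-3-ones generated in this way by acrylate, fumarate and maleimide dienophiles. Two rings are closed: the lactone ring by the acyl transfer just described, and ring B by the intermolecular cycloaddition, which makes C1–C2 and C3–C4 in one step and leaves the lactone as the two-atom bridge of a benzo-fused 2-oxabicyclo[2.2.2]octenone while ring A regains aromaticity. Regiochemistry should follow the pyrylium-olate polarisation of 17: the enolate-like terminus (future C1) bonds to the β-carbon of the caffeate and the oxocarbenium-like terminus (future C4) to the α-carbon. C1 and C4 are tied cis by the bridge, C2 and C3 are trans because the (E)-geometry of 7 is transferred, and the endo orientation of the ester over the diene (secondary orbital overlap) places the C2 aryl group on the lactone side, which becomes cis to the C1 carboxyl. The absolute sense depends on which face of 7 is attacked, for which the only bias is the remote (S)-ester centre, so of the regio-, endo- and face selectivity that the step needs only the first two are secured by the substrates and the face isomers, being diastereomers, are to be separated by chromatography. The temperature is held near 105 °C because the adduct can extrude CO2 on stronger heating.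

Step 9
Reactants: 18 endo bridged lactone adduct
Product: 19 (1S,2S)-2-(2,2-dimethyl-1,3-benzodioxol-5-yl)-3-({[(2S)-3-(2,2-dimethyl-1,3-benzodioxol-5-yl)-1-methoxy-1-oxopropan-2-yl]oxy}carbonyl)-7,8-(isopropylidenedioxy)-1,2-dihydronaphthalene-1-carboxylic acid
Conditions: DBU, CH2Cl2, 0 °C to rt; cold aq citric acid
Reagents that add atoms: none
Why: E1cB β-elimination: DBU removes H3 (α to the ester) and the enolate expels the C4 carboxylate, helped by release of bicyclic strain and by conjugation of the new C3=C4 bond with ring A, while C1 (a bridgehead before opening, then α to a carboxylate) resists deprotonation, so the cis C1/C2 relation should be kept.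

Step 10
Reactants: 19 the C1 carboxylic acid; 4 methyl (2S)-3-(2,2-dimethyl-1,3-benzodioxol-5-yl)-2-hydroxypropanoate
Product: 20 tetra-acetonide of the target: (1S,2S)-1,2-dihydronaphthalene-1,3-dicarboxylate with the (2R)-side chain on the C1 ester and the (2S)-side chain on the C3 ester
Conditions: PPh3, DIAD, THF, 0 °C to rt
Reagents that add atoms: none
Why: Mitsunobu esterification: the alkoxyphosphonium ion of 4 is displaced by the carboxylate of 19 in SN2 fashion, which inverts the carbinol centre from (S) to (R), and because the acid is never activated at its carbonyl group C1 cannot epimerise through a ketene or enol.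

Step 11
Reactants: 20 tetra-acetonide of the target
Product: 21 CNP0237075.1
Conditions: TFA/H2O (9:1), 0 °C to rt, under Ar
Reagents that add atoms: none
Why: Acid-catalysed hydrolysis of the four catechol isopropylidene ketals; methyl and secondary alkyl esters, the conjugated alkene and the four stereocentres are stable to aqueous TFA at room temperature, and exclusion of air protects the free catechols.

**Compound list**

1 | 5-bromo-2,2-dimethyl-1,3-benzodioxole | CC1(C)Oc2ccc(Br)cc2O1 | starting material
2 | methyl (2S)-oxirane-2-carboxylate (methyl (S)-glycidate) | COC(=O)[C@@H]1CO1 | starting material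
3 | (2,2-dimethyl-1,3-benzodioxol-5-yl)magnesium bromide | CC1(C)Oc2ccc([Mg]Br)cc2O1 | intermediate
4 | methyl (2S)-3-(2,2-dimethyl-1,3-benzodioxol-5-yl)-2-hydroxypropanoate | COC(=O)[C@H](Cc1ccc2OC(C)(C)Oc2c1)O | intermediate
5 | acrylic acid | C=CC(=O)O | starting material
6 | (2E)-3-(2,2-dimethyl-1,3-benzodioxol-5-yl)prop-2-enoic acid | OC(=O)/C=C/c1ccc2OC(C)(C)Oc2c1 | intermediate
7 | methyl (2S)-3-(2,2-dimethyl-1,3-benzodioxol-5-yl)-2-{[(2E)-3-(2,2-dimethyl-1,3-benzodioxol-5-yl)prop-2-enoyl]oxy}propanoate | COC(=O)[C@H](Cc1ccc2OC(C)(C)Oc2c1)OC(=O)/C=C/c1ccc2OC(C)(C)Oc2c1 | intermediate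
8 | 2-bromo-3-hydroxy-4-methoxybenzaldehyde | COc1ccc(C=O)c(Br)c1O | starting material
9 | 2-bromo-3,4-dihydroxybenzaldehyde | O=Cc1ccc(O)c(O)c1Br | intermediate
10 | 4-bromo-2,2-dimethyl-1,3-benzodioxole-5-carbaldehyde | O=Cc1ccc2OC(C)(C)Oc2c1Br | intermediate
11 | 4-bromo-5-(dimethoxymethyl)-2,2-dimethyl-1,3-benzodioxole | COC(OC)c1ccc2OC(C)(C)Oc2c1Br | intermediate
12 | diethyl malonate | CCOC(=O)CC(=O)OCC | starting material
13 | diethyl 2-[5-(dimethoxymethyl)-2,2-dimethyl-1,3-benzodioxol-4-yl]propanedioate | CCOC(=O)C(C(=O)OCC)c1c(C(OC)OC)ccc2OC(C)(C)Oc12 | intermediate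
14 | 2-[5-(dimethoxymethyl)-2,2-dimethyl-1,3-benzodioxol-4-yl]propanedioic acid | COC(OC)c1ccc2OC(C)(C)Oc2c1C(C(=O)O)C(=O)O | intermediate
15 | 2-(5-formyl-2,2-dimethyl-1,3-benzodioxol-4-yl)propanedioic acid | O=Cc1ccc2OC(C)(C)Oc2c1C(C(=O)O)C(=O)O | intermediate
16 | 2-(5-formyl-2,2-dimethyl-1,3-benzodioxol-4-yl)acetic acid | O=Cc1ccc2OC(C)(C)Oc2c1CC(=O)O | intermediate
17 | 5,6-(isopropylidenedioxy)-2-benzopyran-3-one (o-quinoid pyranone; the ketal oxygens are on the two ring carbons next to the ring-fusion carbon that bears the CH α to the carbonyl) | O=C1OC=C2C=CC3=C(OC(C)(C)O3)C2=C1 | intermediate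
18 | endo bridged lactone adduct: benzo-fused 2-oxabicyclo[2.2.2]octan-3-one; C1 (S) bridgehead next to the lactone carbonyl, C2 (R) with the 2,2-dimethyl-1,3-benzodioxol-5-yl group on the lactone side, C3 (S) with the (S)-side-chain ester on the benzo side, C4 (R) bridgehead bonded to the ring oxygen, isopropylidenedioxy on C7/C8 | COC(=O)[C@H](Cc1ccc2OC(C)(C)Oc2c1)OC(=O)[C@@H]1[C@H]2OC(=O)[C@H](c3c2ccc2OC(C)(C)Oc32)[C@H]1c1ccc2OC(C)(C)Oc2c1 | intermediate
19 | (1S,2S)-2-(2,2-dimethyl-1,3-benzodioxol-5-yl)-3-({[(2S)-3-(2,2-dimethyl-1,3-benzodioxol-5-yl)-1-methoxy-1-oxopropan-2-yl]oxy}carbonyl)-7,8-(isopropylidenedioxy)-1,2-dihydronaphthalene-1-carboxylic acid | COC(=O)[C@H](Cc1ccc2OC(C)(C)Oc2c1)OC(=O)C1=Cc2ccc3OC(C)(C)Oc3c2[C@@H](C(=O)O)[C@H]1c1ccc2OC(C)(C)Oc2c1 | intermediate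
20 | tetra-acetonide of the target: 1-[(2R)-side chain] 3-[(2S)-side chain] (1S,2S)-2-(2,2-dimethyl-1,3-benzodioxol-5-yl)-7,8-(isopropylidenedioxy)-1,2-dihydronaphthalene-1,3-dicarboxylate, side chain = 3-(2,2-dimethyl-1,3-benzodioxol-5-yl)-1-methoxy-1-oxopropan-2-yl | COC(=O)[C@H](Cc1ccc2OC(C)(C)Oc2c1)OC(=O)C1=Cc2ccc3OC(C)(C)Oc3c2[C@@H](C(=O)O[C@H](Cc2ccc3OC(C)(C)Oc3c2)C(=O)OC)[C@H]1c1ccc2OC(C)(C)Oc2c1 | intermediate
21 | CNP0237075.1: 1-[(2R)-3-(3,4-dihydroxyphenyl)-1-methoxy-1-oxopropan-2-yl] 3-[(2S)-3-(3,4-dihydroxyphenyl)-1-methoxy-1-oxopropan-2-yl] (1S,2S)-2-(3,4-dihydroxyphenyl)-7,8-dihydroxy-1,2-dihydronaphthalene-1,3-dicarboxylate | COC(=O)[C@H](Cc1ccc(O)c(O)c1)OC(=O)C1=Cc2ccc(O)c(O)c2[C@@H](C(=O)O[C@H](Cc2ccc(O)c(O)c2)C(=O)OC)[C@H]1c1ccc(O)c(O)c1 | target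

**Step count**

Total: 11 steps. Longest linear sequence: 8 steps (8 → 9 → 11 → 13 → 16 → 18 → 19 → 20 → 21).

**Steps most likely to fail, with fallbacks**

Step 8. The pyranone may dimerise, or the adduct may lose CO2, faster than the hindered β-aryl acrylate is captured. Attack on the two faces of 7 in endo and exo modes may also proceed without useful bias, leaving the wanted isomer as a minor part of a mixture that resists separation. The fallback sets out from acid 6 and formyl acid 16 and returns at 20. Acid 6 is alkylated with allyl bromide (K2CO3, DMF) to allyl (2E)-3-(2,2-dimethyl-1,3-benzodioxol-5-yl)prop-2-enoate F1. This cheap, achiral dienophile can be used in large excess against slowly added 16 under the Ac2O conditions and should give the racemic endo bridged lactone allyl ester F2. DBU opens F2 to the racemic cis acid F3. Mitsunobu esterification of F3 with 4 (PPh3, DIAD) gives two diastereomeric diesters, from which the (1S,2S) diester F4 is separated. Pd(PPh3)4 with morpholine removes the allyl group to give the C3 acid F5. EDC/DMAP esterification of F5 with a second portion of 4, with retention, gives 20.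

Step 9. After ring opening the amidine may deprotonate C2–H (benzylic and γ to the new acrylate), which would epimerise C2 toward the trans isomer or shift the double bond. It may also deprotonate the side-chain α-carbon and erode its (S) configuration. The fallback sets out from 18 and returns at 19 by a cationic instead of a carbanionic opening. Under anhydrous acid (camphorsulfonic acid or 1–2 % TFA in CH2Cl2, 0 °C) the C4–O bond ionises, since C4 is benzylic and para to the C7 oxygen. Loss of H3 (E1) then gives the same conjugated alkene and the free C1 acid without any carbanion, and no new compound is involved.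

Step 10. The alkoxyphosphonium ion of 4 may eliminate to the cinnamate (β-aryl, α-ester), or the hindered carboxylate may fail to displace it and acylate the hydrazide instead. The fallback sets out from 4 and 19 and returns at 20. Tf2O and 2,6-lutidine (CH2Cl2, −78 °C) convert 4 into methyl (2S)-3-(2,2-dimethyl-1,3-benzodioxol-5-yl)-2-{[(trifluoromethyl)sulfonyl]oxy}propanoate F6. The cesium salt of 19 (Cs2CO3, MeCN, 0 °C) displaces the triflate with inversion to give 20, again without activating the C1 carboxyl.

**Further compounds**

F1 | step 8 | allyl (2E)-3-(2,2-dimethyl-1,3-benzodioxol-5-yl)prop-2-enoate | C=CCOC(=O)/C=C/c1ccc2OC(C)(C)Oc2c1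
F2 | step 8 | racemic endo bridged lactone allyl ester (rel-1S,2R,3S,4R; one enantiomer drawn) | C=CCOC(=O)[C@@H]1[C@H]2OC(=O)[C@H](c3c2ccc2OC(C)(C)Oc32)[C@H]1c1ccc2OC(C)(C)Oc2c1
F3 | step 8 | racemic cis 3-(allyloxycarbonyl)-2-(2,2-dimethyl-1,3-benzodioxol-5-yl)-7,8-(isopropylidenedioxy)-1,2-dihydronaphthalene-1-carboxylic acid (rel-1S,2S; one enantiomer drawn) | C=CCOC(=O)C1=Cc2ccc3OC(C)(C)Oc3c2[C@@H](C(=O)O)[C@H]1c1ccc2OC(C)(C)Oc2c1
F4 | step 8 | (1S,2S) diester: C3 allyl ester, C1 ester of the (2R)-side chain | C=CCOC(=O)C1=Cc2ccc3OC(C)(C)Oc3c2[C@@H](C(=O)O[C@H](Cc2ccc3OC(C)(C)Oc3c2)C(=O)OC)[C@H]1c1ccc2OC(C)(C)Oc2c1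
F5 | step 8 | (1S,2S) C3 carboxylic acid with the (2R)-side-chain ester on C1 | OC(=O)C1=Cc2ccc3OC(C)(C)Oc3c2[C@@H](C(=O)O[C@H](Cc2ccc3OC(C)(C)Oc3c2)C(=O)OC)[C@H]1c1ccc2OC(C)(C)Oc2c1
F0 | step 9 | none | none
F6 | step 10 | methyl (2S)-3-(2,2-dimethyl-1,3-benzodioxol-5-yl)-2-{[(trifluoromethyl)sulfonyl]oxy}propanoate | COC(=O)[C@H](Cc1ccc2OC(C)(C)Oc2c1)OS(=O)(=O)C(F)(F)F
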